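Readings and results were computed with made-up constants; the scatter is artificial.

**Fixed ratio.** This flask holds a racemate with a single-handed catalyst, and the question is how clean the leftover right-handed substrate gets.

in all of them: left-handed substrate 0.80 M; right-handed substrate 0.80 M

| charge | reagent | precatalyst | remark | time |
|---|---|---|---|---|
| Sunday's | 3 equiv | 14 mol% | run made earlier |  |
| Saturday's | 3 equiv | 22 mol% | run made earlier |  |
| flask | 3.00 equiv | 10 mol% |  | 40 min |

| run | time / min | right-handed substrate / % | left-handed substrate / % |
|---|---|---|---|
| Sunday's | 8.00 | 42 | 8 |
| Sunday's | 15.0 | 41 | 0 |
| Sunday's | 25.0 | 34 | 4 |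
| Sunday's | 30.0 | 29 | 1 |
| Saturday's | 4.00 | 46 | 17 |
| Saturday's | 12.0 | 35 | 0 |
| Saturday's | 20.0 | 27 | 0 |
| Saturday's | 30.0 | 22 | 1 |

(standard deviation of a reading: 2 percentage points)

- free catalyst is single-handed; left-handed substrate and right-handed substrate are mirror images of each other, charged as a racemate, each of them at the stated concentration
- candidate steps: free catalyst + left-handed substrate <-> catalyst intermediate A; free catalyst + right-handed substrate <-> catalyst intermediate B; reagent + catalyst intermediate A -> free catalyst + left-handed product; reagent + catalyst intermediate B -> free catalyst + right-handed product; reagent <-> dormant form; reagent + free catalyst -> spent catalyst; precatalyst -> free catalyst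

* whether the excess of right-handed substrate over left-handed substrate among what is left of the two reaches 98% by 40 min (no / yes)
* the highest excess of right-handed substrate over left-handed substrate among what is left of the two up to 40 min

While each mirror image falls in proportion to its own amount, and the two proportions keep a fixed ratio, the logarithm of the fraction left of the left-handed substrate, over the same logarithm for the right-handed, stays constant at any loading and time. This is the selectivity factor. Sunday's first readings give 10.5 and Saturday's give 12.9.

**The bar.** An excess of 98% caps left-handed over right-handed substrate remaining at 0.0101. This ceiling ratio is one minus the excess, over one plus the excess.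

**My reckoning.** I take the log fall of the right-handed substrate as proportional to time and loading, starting from Sunday's 29% at 30.0 min. 0.519 is then its log fall in this flask, so this flask keeps about 29.8% at 40 min. The left-handed substrate must therefore reach 0.301%, which needs a factor of 9.86. Both readings stand above that. On this reckoning the lower one leaves 0.214% and gives an excess of 98.6%, so I say yes, narrowly.

**The border.** The needed amount in my reckoning is 0.301% against a scatter of 2 percentage points, so the rule is carried far below what these readings resolve.

**The forecast.** It says no, with a top of 97.6%, holding that the ratio “does not depend on catalyst loading or time”. That differs from my yes.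

**The flask.** The answer is yes: the wanted excess comes at 23.4 min, and the top is 99.9%.

    free catalyst + left-handed substrate ⇌ catalyst intermediate A (K = 14.0 M⁻¹, k = 39.0 M⁻¹ min⁻¹)
    free catalyst + right-handed substrate ⇌ catalyst intermediate B (K = 4.10 M⁻¹, k = 9.30 M⁻¹ min⁻¹)
    reagent + catalyst intermediate A → free catalyst + left-handed product (k = 1.20 M⁻¹ min⁻¹)
    reagent + catalyst intermediate B → free catalyst + right-handed product (k = 0.110 M⁻¹ min⁻¹)
    reagent ⇌ dormant form (K = 0.540, k = 0.0110 min⁻¹)
    reagent + free catalyst → spent catalyst (k = 0.0180 M⁻¹ min⁻¹)
    precatalyst → free catalyst (k = 0.510 min⁻¹)

**The ceiling.** At 40.0 min this flask's ratio of left-handed to right-handed substrate is 2.94 × 10⁻⁴, under the ceiling. The largest single effect I can show is catalyst intermediate B returning to free catalyst and right-handed substrate, though it need not be the main reason. The same flask without that return ends at an excess of 27.1%, a ratio of 0.574, over the ceiling.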